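**Plan**
- The target is a (3R)-isoflavan with C3 as its only stereocentre. Retrosynthesis: unmask the two phenols last, return C2 to the acetal oxidation level, then cut ring C at O1–C2 and C3–C4 in one retro-[4+2] step.
- The enabling feature is the 2-oxybenzyl unit of ring A (O1–C8a=C4a–C4H2, with the 7-oxygen para to C4a). It is a latent o-quinone methide, a 1-oxadiene. C2–C3 is the two-carbon partner, and its aryl-bearing C3 becomes the nucleophilic end once C2 is an enol ether carbon.
- Forward order: the chromene of ring B is built first (propargyl ether Claisen rearrangement, electrocyclisation) and extended to an (E)-enol ether. Ring A is prenylated before the union. Ring C is closed last by the cycloaddition.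
- Stereochemistry: the enol ether oxygen belongs to (1R,2S)-trans-2-phenylcyclohexanol, which steers the face of the enol ether and so sets C3. The auxiliary leaves with the C2 oxygen on ionic hydrogenation.
- Helpers: ortho O-Boc (quinone methide trigger), para O-Boc and O-TIPS (phenol protection), C2 alkoxy group (polarity and chirality).

Key step: step 9

Assumption: enol ether 11 is taken to react in its s-trans conformation with the carbinol C–H of the auxiliary in the enol ether plane, so that the phenyl ring covers the Re face of the oxygen-bearing carbon and the quinone methide adds to the other face to give the (2S,3R) adduct; should the facial sense be the reverse, the (1S,2R) alcohol is used in step 5 with no other change.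

**Route**

Step 1
Reactants: 1 2,4-dihydroxybenzaldehyde; 2 triisopropylsilyl chloride
Product: 3 2-hydroxy-4-[(triisopropylsilyl)oxy]benzaldehyde
Conditions: TIPSCl (1.05 equiv), imidazole, CH2Cl2, 0 °C
Reagents that add atoms: triisopropylsilyl chloride (2), CC(C)[Si](Cl)(C(C)C)C(C)C
Why: The 2-hydroxyl is tied up in a hydrogen bond to the aldehyde while the 4-hydroxyl is free and more acidic, so silyl ether formation should take place at O4 only.

Step 2
Reactants: 3 2-hydroxy-4-[(triisopropylsilyl)oxy]benzaldehyde; 4 3-chloro-3-methylbut-1-yne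
Product: 5 2-[(2-methylbut-3-yn-2-yl)oxy]-4-[(triisopropylsilyl)oxy]benzaldehyde
Conditions: DBU, CuCl2 (cat.), MeCN, 0 °C → rt
Reagents that add atoms: 3-chloro-3-methylbut-1-yne (4), C#CC(C)(C)Cl
Why: Copper-catalysed propargylic substitution (copper acetylide, then a copper-stabilised propargyl cation) should let even the chelated phenoxide be O-alkylated at the tertiary carbon, as in the usual preparation of aryl 1,1-dimethylpropargyl ethers.

Step 3
Reactants: 5 2-[(2-methylbut-3-yn-2-yl)oxy]-4-[(triisopropylsilyl)oxy]benzaldehyde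
Product: 7 2,2-dimethyl-5-[(triisopropylsilyl)oxy]-2H-chromene-8-carbaldehyde, via allenyl phenol 6 (not isolated)
Conditions: xylenes, 140 °C
Reagents that add atoms: none
Why: The aromatic propargyl Claisen rearrangement can only go to C3 because C1 carries the formyl group, and the allenyl phenol should close to the 2,2-dimethylchromene by 1,5-hydrogen shift and oxa-6π electrocyclisation.

Step 4
Reactants: 7 2,2-dimethyl-5-[(triisopropylsilyl)oxy]-2H-chromene-8-carbaldehyde; 8 iodoform
Product: 9 8-[(E)-2-iodoethenyl]-2,2-dimethyl-5-[(triisopropylsilyl)oxy]-2H-chromene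
Conditions: CrCl2, CHI3, THF, 0 °C → rt
Reagents that add atoms: iodoform (8), IC(I)I
Why: Takai olefination of an aryl aldehyde through a geminal dichromium species should give the (E)-vinyl iodide and leave the silyl ether and the chromene untouched.

Step 5
Reactants: 9 8-[(E)-2-iodoethenyl]-2,2-dimethyl-5-[(triisopropylsilyl)oxy]-2H-chromene; 10 (1R,2S)-trans-2-phenylcyclohexan-1-ol
Product: 11 2,2-dimethyl-8-[(E)-2-{[(1R,2S)-2-phenylcyclohexyl]oxy}ethenyl]-5-[(triisopropylsilyl)oxy]-2H-chromene
Conditions: CuI (10 mol %), 3,4,7,8-tetramethyl-1,10-phenanthroline (20 mol %), Cs2CO3, toluene, 80 °C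
Reagents that add atoms: (1R,2S)-trans-2-phenylcyclohexan-1-ol (10), O[C@@H]1CCCC[C@H]1c1ccccc1
Why: Ullmann-type copper-catalysed C–O coupling of a vinyl iodide with an alcohol goes with retention of double-bond geometry, so the auxiliary should arrive as the oxygen of an (E)-enol ether.

Step 6
Reactants: 12 5-bromo-2,4-dihydroxybenzaldehyde; 13 di-tert-butyl dicarbonate
Product: 14 5-bromo-2,4-bis[(tert-butoxycarbonyl)oxy]benzaldehyde
Conditions: Boc2O (2.2 equiv), i-Pr2NEt, DMAP (cat.), THF, 0 °C → rt
Reagents that add atoms: di-tert-butyl dicarbonate (13), CC(C)(C)OC(=O)OC(=O)OC(C)(C)C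
Why: DMAP-catalysed acylation should turn both phenols into tert-butyl carbonates, the ortho one being the later trigger of the quinone methide and the para one the protecting group of O7.

Step 7
Reactants: 14 5-bromo-2,4-bis[(tert-butoxycarbonyl)oxy]benzaldehyde; 15 tributyl(3-methylbut-2-en-1-yl)stannane
Product: 16 2,4-bis[(tert-butoxycarbonyl)oxy]-5-(3-methylbut-2-en-1-yl)benzaldehyde
Conditions: Pd(PPh3)4 (5 mol %), toluene, 100 °C
Reagents that add atoms: tributyl(3-methylbut-2-en-1-yl)stannane (15), CCCC[Sn](CCCC)(CCCC)CC=C(C)C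
Why: The Stille coupling runs under neutral conditions that the aldehyde and both carbonates tolerate and should deliver the prenyl group through its primary carbon.

Step 8
Reactants: 16 2,4-bis[(tert-butoxycarbonyl)oxy]-5-(3-methylbut-2-en-1-yl)benzaldehyde
Product: 17 {2,4-bis[(tert-butoxycarbonyl)oxy]-5-(3-methylbut-2-en-1-yl)phenyl}methanol
Conditions: NaBH(OAc)3, AcOH, 1,2-dichloroethane, rt → 50 °C
Reagents that add atoms: none
Why: Hydride reduction with an acyloxyborohydride under weakly acidic conditions should give the alcohol without a free alkoxide, which would start the carbonate shift and quinone methide formation too early, and it leaves the prenyl double bond alone.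

Step 9
Reactants: 17 {2,4-bis[(tert-butoxycarbonyl)oxy]-5-(3-methylbut-2-en-1-yl)phenyl}methanol; 11 2,2-dimethyl-8-[(E)-2-{[(1R,2S)-2-phenylcyclohexyl]oxy}ethenyl]-5-[(triisopropylsilyl)oxy]-2H-chromene
Product: 19 tert-butyl (2S,3R)-3-{2,2-dimethyl-5-[(triisopropylsilyl)oxy]-2H-chromen-8-yl}-6-(3-methylbut-2-en-1-yl)-2-{[(1R,2S)-2-phenylcyclohexyl]oxy}-3,4-dihydro-2H-chromen-7-yl carbonate, via o-quinone methide 18 (not isolated)
Conditions: 17 (1.5 equiv), 11 (1.0 equiv), t-BuMgCl (1.05 equiv on 17, slow addition), toluene–Et2O, −78 °C → rt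
Reagents that add atoms: none
Why: Deprotonation of 17 by the hindered Grignard reagent starts an O-to-O shift of the ortho Boc group onto the benzylic alkoxide, and the magnesium phenoxide so freed expels tert-butyl carbonate in a 1,4-elimination to give o-quinone methide 18 at low temperature. 18 is an electron-poor 1-oxadiene and is taken up by the electron-rich enol ether 11 in an inverse-electron-demand hetero-Diels–Alder reaction; the closest known reaction types are the low-temperature cycloadditions of o-quinone methides with enol ethers of trans-2-phenylcyclohexanol and the cycloadditions of β-alkoxystyrenes that give 2-alkoxy-3-arylchromans. Ring C is closed in the [4+2] mode, O1 adding to the alkoxy-bearing carbon and the methylene carbon C4 to the aryl-bearing carbon, so that O1–C2 and C3–C4 form in one operation with re-aromatisation of ring A as the driving force. C3 is controlled by the auxiliary, whose phenyl ring covers one face of the s-trans enol ether so that the quinone methide adds to the open face (3R); C2 follows from the suprafacial addition to the (E)-alkene (2,3-trans, 2S) and is only a temporary centre. The regiochemistry is secured by the polarity of the partners (nucleophilic β-carbon onto the electrophilic exocyclic methylene), and the step also needs the enol ether to win over the chromene and prenyl double bonds and over self-condensation of 18, which its higher nucleophilicity, the slow release of 18 and the low temperature should secure.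

Step 10
Reactants: 19 tert-butyl (2S,3R)-3-{2,2-dimethyl-5-[(triisopropylsilyl)oxy]-2H-chromen-8-yl}-6-(3-methylbut-2-en-1-yl)-2-{[(1R,2S)-2-phenylcyclohexyl]oxy}-3,4-dihydro-2H-chromen-7-yl carbonate
Product: 20 tert-butyl (3R)-3-{2,2-dimethyl-5-[(triisopropylsilyl)oxy]-2H-chromen-8-yl}-6-(3-methylbut-2-en-1-yl)-3,4-dihydro-2H-chromen-7-yl carbonate
Conditions: Et3SiH (5 equiv), BF3·OEt2 (2 equiv), CH2Cl2, −78 → −40 °C; Et3N, then NaHCO3 (aq.)
Reagents that add atoms: none
Why: Ionic hydrogenation of a 2-alkoxychroman, in which the Lewis acid ionises the exocyclic C2–O bond at the more basic alkyl oxygen and the cyclic oxocarbenium ion should take hydride from the silane faster than it loses the C3 proton, so that C3 is kept and the auxiliary is released.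

Step 11
Reactants: 20 tert-butyl (3R)-3-{2,2-dimethyl-5-[(triisopropylsilyl)oxy]-2H-chromen-8-yl}-6-(3-methylbut-2-en-1-yl)-3,4-dihydro-2H-chromen-7-yl carbonate
Product: 22 (3R)-3-(5-hydroxy-2,2-dimethyl-2H-chromen-8-yl)-6-(3-methylbut-2-en-1-yl)-3,4-dihydro-2H-chromen-7-ol, via mono-silyl ether 21 (not isolated)
Conditions: K2CO3 (cat.), MeOH–THF, rt; then Bu4NF, AcOH, THF, 0 °C
Reagents that add atoms: none
Why: Methanolysis of the aryl carbonate followed by buffered fluoride cleavage of the aryl silyl ether is neither acidic nor reducing, so the o-prenylphenol, the chromene and the C3 centre should survive.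

**Compound list**

1 | 2,4-dihydroxybenzaldehyde | O=Cc1ccc(O)cc1O | starting material
2 | triisopropylsilyl chloride | CC(C)[Si](Cl)(C(C)C)C(C)C | starting material
3 | 2-hydroxy-4-[(triisopropylsilyl)oxy]benzaldehyde | O=Cc1ccc(O[Si](C(C)C)(C(C)C)C(C)C)cc1O | intermediate
4 | 3-chloro-3-methylbut-1-yne | C#CC(C)(C)Cl | starting material
5 | 2-[(2-methylbut-3-yn-2-yl)oxy]-4-[(triisopropylsilyl)oxy]benzaldehyde | O=Cc1ccc(O[Si](C(C)C)(C(C)C)C(C)C)cc1OC(C)(C)C#C | intermediate
6 | 2-hydroxy-3-(3-methylbuta-1,2-dien-1-yl)-4-[(triisopropylsilyl)oxy]benzaldehyde | O=Cc1ccc(O[Si](C(C)C)(C(C)C)C(C)C)c(C=C=C(C)C)c1O | intermediate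
7 | 2,2-dimethyl-5-[(triisopropylsilyl)oxy]-2H-chromene-8-carbaldehyde | O=Cc1ccc(O[Si](C(C)C)(C(C)C)C(C)C)c2c1OC(C)(C)C=C2 | intermediate
8 | iodoform | IC(I)I | starting material
9 | 8-[(E)-2-iodoethenyl]-2,2-dimethyl-5-[(triisopropylsilyl)oxy]-2H-chromene | I/C=C/c1ccc(O[Si](C(C)C)(C(C)C)C(C)C)c2c1OC(C)(C)C=C2 | intermediate
10 | (1R,2S)-trans-2-phenylcyclohexan-1-ol | O[C@@H]1CCCC[C@H]1c1ccccc1 | starting material
11 | 2,2-dimethyl-8-[(E)-2-{[(1R,2S)-2-phenylcyclohexyl]oxy}ethenyl]-5-[(triisopropylsilyl)oxy]-2H-chromene | O(/C=C/c1ccc(O[Si](C(C)C)(C(C)C)C(C)C)c2c1OC(C)(C)C=C2)[C@@H]1CCCC[C@H]1c1ccccc1 | intermediate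
12 | 5-bromo-2,4-dihydroxybenzaldehyde | O=Cc1cc(Br)c(O)cc1O | starting material
13 | di-tert-butyl dicarbonate | CC(C)(C)OC(=O)OC(=O)OC(C)(C)C | starting material
14 | 5-bromo-2,4-bis[(tert-butoxycarbonyl)oxy]benzaldehyde | O=Cc1cc(Br)c(OC(=O)OC(C)(C)C)cc1OC(=O)OC(C)(C)C | intermediate
15 | tributyl(3-methylbut-2-en-1-yl)stannane | CCCC[Sn](CCCC)(CCCC)CC=C(C)C | starting material
16 | 2,4-bis[(tert-butoxycarbonyl)oxy]-5-(3-methylbut-2-en-1-yl)benzaldehyde | O=Cc1cc(CC=C(C)C)c(OC(=O)OC(C)(C)C)cc1OC(=O)OC(C)(C)C | intermediate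
17 | {2,4-bis[(tert-butoxycarbonyl)oxy]-5-(3-methylbut-2-en-1-yl)phenyl}methanol | OCc1cc(CC=C(C)C)c(OC(=O)OC(C)(C)C)cc1OC(=O)OC(C)(C)C | intermediate
18 | tert-butyl [4-methylidene-6-(3-methylbut-2-en-1-yl)-3-oxocyclohexa-1,5-dien-1-yl] carbonate (o-quinone methide) | C=C1C=C(CC=C(C)C)C(OC(=O)OC(C)(C)C)=CC1=O | intermediate
19 | tert-butyl (2S,3R)-3-{2,2-dimethyl-5-[(triisopropylsilyl)oxy]-2H-chromen-8-yl}-6-(3-methylbut-2-en-1-yl)-2-{[(1R,2S)-2-phenylcyclohexyl]oxy}-3,4-dihydro-2H-chromen-7-yl carbonate (2,3-trans) | CC(C)=CCc1cc2c(cc1OC(=O)OC(C)(C)C)O[C@H](O[C@@H]1CCCC[C@H]1c1ccccc1)[C@@H](c1ccc(O[Si](C(C)C)(C(C)C)C(C)C)c3c1OC(C)(C)C=C3)C2 | intermediate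
20 | tert-butyl (3R)-3-{2,2-dimethyl-5-[(triisopropylsilyl)oxy]-2H-chromen-8-yl}-6-(3-methylbut-2-en-1-yl)-3,4-dihydro-2H-chromen-7-yl carbonate | CC(C)=CCc1cc2c(cc1OC(=O)OC(C)(C)C)OC[C@@H](c1ccc(O[Si](C(C)C)(C(C)C)C(C)C)c3c1OC(C)(C)C=C3)C2 | intermediate
21 | (3R)-3-{2,2-dimethyl-5-[(triisopropylsilyl)oxy]-2H-chromen-8-yl}-6-(3-methylbut-2-en-1-yl)-3,4-dihydro-2H-chromen-7-ol | CC(C)=CCc1cc2c(cc1O)OC[C@@H](c1ccc(O[Si](C(C)C)(C(C)C)C(C)C)c3c1OC(C)(C)C=C3)C2 | intermediate
22 | (3R)-3-(5-hydroxy-2,2-dimethyl-2H-chromen-8-yl)-6-(3-methylbut-2-en-1-yl)-3,4-dihydro-2H-chromen-7-ol | CC(C)=CCc1cc2c(cc1O)OC[C@@H](c1ccc(O)c3c1OC(C)(C)C=C3)C2 | target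

**Step count and risks**

Total step count: 11.
Longest linear sequence: 8 steps (steps 1 to 5, then 9 to 11); the ring A branch (steps 6 to 8) joins at step 9.

Steps most likely to fail:

Step 9. The auxiliary may discriminate the two faces too weakly at the β-carbon, which lies far from it. Any (Z)-isomer carried in 11 would add with the opposite sense at C3. The hindered β-aryl enol ether may also add so slowly that self-condensation of the quinone methide takes over.
Fallback, from 11 and 17, returning at 21. Enol ether 11 is hydrolysed (oxalic acid, THF–H2O) to 2-{2,2-dimethyl-5-[(triisopropylsilyl)oxy]-2H-chromen-8-yl}acetaldehyde F1, with recovery of 10. Pinnick oxidation (NaClO2, NaH2PO4, 2-methylbut-2-ene) gives the arylacetic acid F2. This is joined through its pivaloyl mixed anhydride (t-BuCOCl, Et3N; then the lithium salt of (R)-4-benzyl-1,3-oxazolidin-2-one) to give the imide F3. Alcohol 17 is converted (CBr4, PPh3, CH2Cl2, 0 °C) into the benzyl bromide F4. Evans alkylation of the sodium enolate of F3 (NaN(SiMe3)2, THF, −78 °C) with F4 should give the (2R)-imide F5 by attack on the enolate face away from the benzyl group. LiBH4 (THF, 0 °C) takes off the oxazolidinone to give the primary alcohol F6, and K2CO3 in MeOH removes both carbonates to give the triol F7. Mitsunobu ring closure (PPh3, DIAD, THF, high dilution) of the primary alcohol onto the ortho phenol gives 21, which is desilylated as in the second stage of step 11.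

Step 10. The oxocarbenium ion may lose the C3 proton faster than it takes up hydride, which would racemise C3 through the achiral 3-aryl-4H-chromene. Endocyclic C–O cleavage may lead to the ring-opened ether. The Lewis acid may also attack the carbonate, the prenyl group or the chromene.
Fallback, from 19, returning at 20. 19 is treated with PhSH and BF3·OEt2 (CH2Cl2, −78 °C) to give the 2-(phenylsulfanyl)chroman F8 (C2 epimers), the thiol being a much faster trap for the oxocarbenium ion than the silane. The C–S bond is then cut in a radical chain (Bu3SnH, AIBN, benzene, 80 °C), in which the C2 radical takes hydrogen from the stannane without touching C3, to give 20.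

Step 5. Coupling of the hindered secondary alkoxide may be slow, with competing loss of the aryl silyl ether under the basic conditions and erosion of the double-bond geometry.
Fallback, from 10 and 7, returning at 11. A Horner–Wittig olefination replaces the C–O coupling and makes step 4 unnecessary. 10 is converted with paraformaldehyde and Me3SiCl into the chloromethyl ether F9. Arbuzov reaction with ethyl diphenylphosphinite gives the phosphine oxide F10. Lithiation (LiN(i-Pr)2, THF, −78 °C) and addition to aldehyde 7 gives β-hydroxy phosphine oxides, from which the threo adducts F11 are separated on silica; these are two diastereomers that differ in their relation to the auxiliary, and one is drawn. Syn elimination of diphenylphosphinate (NaH, THF) should then give 11 as the pure (E)-isomer.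

**Further compounds**

F1 | step 9 | 2-{2,2-dimethyl-5-[(triisopropylsilyl)oxy]-2H-chromen-8-yl}acetaldehyde | O=CCc1ccc(O[Si](C(C)C)(C(C)C)C(C)C)c2c1OC(C)(C)C=C2
F2 | step 9 | 2-{2,2-dimethyl-5-[(triisopropylsilyl)oxy]-2H-chromen-8-yl}acetic acid | OC(=O)Cc1ccc(O[Si](C(C)C)(C(C)C)C(C)C)c2c1OC(C)(C)C=C2
F3 | step 9 | (4R)-4-benzyl-3-({2,2-dimethyl-5-[(triisopropylsilyl)oxy]-2H-chromen-8-yl}acetyl)-1,3-oxazolidin-2-one | O=C(Cc1ccc(O[Si](C(C)C)(C(C)C)C(C)C)c2c1OC(C)(C)C=C2)N1[C@H](Cc2ccccc2)COC1=O
F4 | step 9 | 2,4-bis[(tert-butoxycarbonyl)oxy]-5-(3-methylbut-2-en-1-yl)benzyl bromide | BrCc1cc(CC=C(C)C)c(OC(=O)OC(C)(C)C)cc1OC(=O)OC(C)(C)C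
F5 | step 9 | (4R)-4-benzyl-3-[(2R)-3-{2,4-bis[(tert-butoxycarbonyl)oxy]-5-(3-methylbut-2-en-1-yl)phenyl}-2-{2,2-dimethyl-5-[(triisopropylsilyl)oxy]-2H-chromen-8-yl}propanoyl]-1,3-oxazolidin-2-one | O=C([C@H](Cc1cc(CC=C(C)C)c(OC(=O)OC(C)(C)C)cc1OC(=O)OC(C)(C)C)c1ccc(O[Si](C(C)C)(C(C)C)C(C)C)c2c1OC(C)(C)C=C2)N1[C@H](Cc2ccccc2)COC1=O
F6 | step 9 | di-tert-butyl {4-[(2R)-2-{2,2-dimethyl-5-[(triisopropylsilyl)oxy]-2H-chromen-8-yl}-3-hydroxypropyl]-6-(3-methylbut-2-en-1-yl)-1,3-phenylene} dicarbonate | OC[C@H](Cc1cc(CC=C(C)C)c(OC(=O)OC(C)(C)C)cc1OC(=O)OC(C)(C)C)c1ccc(O[Si](C(C)C)(C(C)C)C(C)C)c2c1OC(C)(C)C=C2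
F7 | step 9 | 4-[(2R)-2-{2,2-dimethyl-5-[(triisopropylsilyl)oxy]-2H-chromen-8-yl}-3-hydroxypropyl]-6-(3-methylbut-2-en-1-yl)benzene-1,3-diol | OC[C@H](Cc1cc(CC=C(C)C)c(O)cc1O)c1ccc(O[Si](C(C)C)(C(C)C)C(C)C)c2c1OC(C)(C)C=C2
F8 | step 10 | tert-butyl (3R)-3-{2,2-dimethyl-5-[(triisopropylsilyl)oxy]-2H-chromen-8-yl}-6-(3-methylbut-2-en-1-yl)-2-(phenylsulfanyl)-3,4-dihydro-2H-chromen-7-yl carbonate (C2 epimers) | CC(C)=CCc1cc2c(cc1OC(=O)OC(C)(C)C)OC(Sc1ccccc1)[C@@H](c1ccc(O[Si](C(C)C)(C(C)C)C(C)C)c3c1OC(C)(C)C=C3)C2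
F9 | step 5 | (1R,2S)-1-(chloromethoxy)-2-phenylcyclohexane | ClCO[C@@H]1CCCC[C@H]1c1ccccc1
F10 | step 5 | diphenyl({[(1R,2S)-2-phenylcyclohexyl]oxy}methyl)phosphane oxide | O=P(CO[C@@H]1CCCC[C@H]1c1ccccc1)(c1ccccc1)c1ccccc1
F11 | step 5 | (1R,2S)-1-{2,2-dimethyl-5-[(triisopropylsilyl)oxy]-2H-chromen-8-yl}-2-(diphenylphosphoryl)-2-{[(1R,2S)-2-phenylcyclohexyl]oxy}ethan-1-ol (threo adduct, one of two) | O=P(c1ccccc1)(c1ccccc1)[C@H](O[C@@H]1CCCC[C@H]1c1ccccc1)[C@H](O)c1ccc(O[Si](C(C)C)(C(C)C)C(C)C)c2c1OC(C)(C)C=C2
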